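The constants used here were drawn at random within sensible limits; the flask was simulated.

Which form of the catalyst holds the most when the asked conversion is reached, and should you plan the next run on the catalyst you weigh in, or on less?

left-handed substrate 0.050 M; gas 1.7 mM (held); free catalyst 0.75 mol%; impurity 0.29 mM; right-handed substrate 0.050 M

    reagent + catalyst intermediate B → free catalyst + right-handed product (k1 = 29000 M⁻¹ h⁻¹)
    free catalyst + left-handed substrate ⇌ catalyst intermediate A (K2 = 24 M⁻¹, k2 = 1300 M⁻¹ h⁻¹)
    free catalyst + right-handed substrate ⇌ catalyst intermediate B (K3 = 25 M⁻¹, k3 = 1700 M⁻¹ h⁻¹)
    reagent + catalyst intermediate A → free catalyst + left-handed product (k4 = 69000 M⁻¹ h⁻¹)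
    free catalyst + impurity → spent catalyst (k5 = 1.2 × 10⁵ M⁻¹ h⁻¹)
    gas ⇌ reagent, rate k6*(csat - [reagent]) (k6 = 1.4 h⁻¹, csat = 1.7 mM)

- free catalyst is single-handed; left-handed substrate and right-handed substrate are mirror images of each other, charged as a racemate, each of them at the stated concentration
- at the start none of reagent is dissolved
- charge of left-handed substrate (flask): 0.050 M

1. the form that holds most of the catalyst when 30% of the left-handed substrate and right-handed substrate together are converted (spent catalyst / catalyst intermediate B / free catalyst / catalyst intermediate A)
2. its share of the catalyst then

Start with the charge. The loading is reckoned on the left-handed substrate, so the flask holds 0.375 mM of catalyst against 0.29 mM of impurity, and each impurity takes one free catalyst for good. Now take the spent share, impurity charged over catalyst charged: 77.3%. The impurity is the limiting reagent of that capture, so the share stands once the capture has finished, and you must ask how long that takes.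

While no reagent is dissolved, the two substrates hold the catalyst in its intermediates, which leaves 29.0% of it free. On a first round, reckoned with the whole charge working, the impurity has a half-life of 3.19 min. But the catalyst falls one for one with the impurity, so the capture is second-order and its half-life lengthens as it goes. Now put the first answer back: near the end of the capture, just 0.0850 mM of catalyst remains, and the same free fraction of that gives a half-life of 14.1 min. Meanwhile, the asked conversion needs 30.0 mM of reagent, and the gas delivers at most 2.38 mM h⁻¹, so it takes at least 12.6 h. The capture finishes first because its slow tail is much shorter than that. My answer is therefore spent catalyst at 77.3%, and the next run should be budgeted on 0.0850 mM of working catalyst.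

The forecast also names spent catalyst, at 77%, within 38% to 78%, with the impurity “used up irreversibly”.

The simulation gives spent catalyst as the largest form at 20.9 h, with 77.3% of the catalyst. In this flask the tail half-life of 14.1 min is far shorter than those 20.9 h, and at 3.00 h the impurity already stands at 0% of its charge, spent catalyst at 77.3%, and the two products at 2.60% and 1.59%. At 53.5 h, spent catalyst still holds 77.3% of the catalyst, which leaves 22.7% in the working forms.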